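**The ratio.** The length I had to give was a ratio: D in chains over chains begun, living and dead together.

| flask | D | Z | remark | time |
|---|---|---|---|---|
| north | 0.72 M | 11 mM | run made earlier |  |
| north-west | 0.72 M | 14 mM | run made earlier |  |
| Sunday's | 0.72 M | 7.2 mM |  | 2.5 h |
| Wednesday's | 3.0 M | 7.2 mM |  | 2.5 h |

| run | time / min | J / % |
|---|---|---|
| north | 5.00 | 9.7 |
| north | 12.0 | 35.8 |
| north | 25.0 | 54.2 |
| north | 40.0 | 55.3 |
| north | 50.0 | 55.4 |
| north-west | 4.00 | 7.4 |
| north-west | 8.00 | 25.5 |
| north-west | 15.0 | 46.9 |
| north-west | 30.0 | 54.6 |
| north-west | 50.0 | 55.2 |

(readings scatter by 0.5 percentage points)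

- which of the two ends with the longer chains by the average number of monomer units in a chain (chains begun, living or dead) ("neither" if they lie within 10 %) (Sunday's / Wednesday's / neither)
- average number of monomer units in a chain (chains begun, living or dead) at the end, Sunday's
- average number of monomer units in a chain (chains begun, living or dead) at the end, Wednesday's

- the average divides the monomer in chains by the number of chains begun, living and dead together
- the earlier runs do not show the number of chains; that part of a forecast is a guess

**First try.** I wrote the balance of Z, the smaller charge: Z charged equals whatever has not begun a chain plus chains begun. If each Z began one chain and every D entered a chain, Sunday's flask would give 100 and Wednesday's 417.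

**The ceiling.** But the earlier runs stopped short. The north run ended at 55.4 % and the north-west run at 55.2 %. That gap of 0.2 percentage points is less than the scatter of 0.5 points, though Z differed, 11 mM against 14 mM. So the ceiling did not follow Z. The last north reading put 0.321 M of D outside the chains. I took this as the D that stands beside the chains, the equilibrium monomer concentration [D]e. The length is then charged D less [D]e, over charged Z. That gave 55.4 for Sunday's flask and 372 for Wednesday's.

**A doubt.** Both earlier runs charged the same D, so a fixed percentage fitted them too. Wednesday's flask would then reach 231. That is still more than Sunday's 55.4, so this doubt touched the size and not the direction. I kept the equilibrium.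

**Another doubt.** Did Z finish? The readings show no chain count, so this part was a guess. The north run rose twice as fast after 5.00 min as before it, which I read as a slow start. But the north run read 54.2 % by 25.0 min, and 2.5 h is longer. So I counted one chain per Z charged.

**The forecast.** The forecast named Wednesday's, with 55.4 (49 to 68) for Sunday's flask and 372 (310 to 460) for Wednesday's. It held that “initiation and equilibrium should be complete in both new runs”. My reckoning stood with it.

**The flask.** Sunday's flask ended at 55.0 and Wednesday's at 371.

    D + Q → J + Q, rate k1*[Q]*[D] (k = 0.340 L mol⁻¹ s⁻¹)
    D + G → Q + J (k = 0.0340 L mol⁻¹ s⁻¹)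
    J + Q → D + Q, rate k3*[Q] as long as [J] is above zero (k = 0.110 s⁻¹)
    Z → G (k = 0.00170 s⁻¹)
    2 D → L (k = 2.10 × 10⁻⁷ L mol⁻¹ s⁻¹)

In Wednesday's flask the half-life of Z on its way to G was 0.11 h, much shorter than the 2.5 h of the run, and at the end Z stood at 0 % of its charge, with Q, the living end, at 0.00720 M. There J was made at 1.00 times the rate it was used up, each step taken net, and J stood at 89.1 % of the D charged, where charged D less [D]e gives 89.3 %. For the neighbour of Wednesday's flask with 0.0043 M of Z, charged D less [D]e over that Z gives 623, and that flask stood at 622.

(The runs come from a simulation on assumed constants; noise was put on by code.)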